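Its constants stand for no real mixture, and the outcome is calculated.

You read these flasks at 4.0 d, so the thing to count is how many times each product has had the chance to go back to starting material by then.

    starting material + protic impurity → quenched substrate (k1 = 0.0079 L mol⁻¹ min⁻¹)
    starting material ⇌ isomer of the product (K2 = 2.7, k2 = 4.6 × 10⁻⁴ min⁻¹)
    starting material ⇌ target (K3 = 0.42, k3 = 8.3 × 10⁻⁴ min⁻¹)

the same everywhere: starting material 0.050 M; time 4.0 d

|  | protic impurity |
|---|---|
| epsilon | 0.0250 M |
| alpha | 0.0500 M |
| beta | 0.100 M |
| eta | 0.200 M |
| gamma | 0.400 M |

- share of target in all that became target or isomer of the product for epsilon, alpha, beta, eta, gamma, in this order
- how the row runs (falls, then rises / rises, then falls / falls all the way / rises all the way / hardly changes)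

- "hardly changes" means that all values lie within two and a half points (for a concentration: within two and a half percent of the largest)
- run time (epsilon): 4.0 d

The quantity to carry is the target's return count, the reading time multiplied by the forward rate constant of its step and divided by that step's equilibrium constant, 11.4. The same count for the isomer of the product is 0.981, much smaller.

Climb the ladder from the fast end. On the first rung, target and starting material relax into each other with a half-life of 0.172 d by that step alone, shorter than the 0.764 d of the isomer's step, and short against the reading time. In epsilon, the flask therefore soon holds target near pre-equilibrium with starting material, while the isomer fills up behind it. The quench, a pseudo-first-order loss of starting material, moves along the ladder with the charge of protic impurity. At the impurity as charged, its lifetime is 0.220 d in gamma, shorter than the 3.52 d in epsilon. On the top rung stands the isomer's return lifetime, 4.08 d, longer than the quench lifetime in gamma.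

So in gamma, the quench removes starting material sooner than the isomer can come back. Its lifetime there is also shorter than the target's return lifetime of 0.351 d, so the target may trail for a while. With its high return count, the target should still follow starting material down, and the isomer should lag further. My reckoning stops at a direction. I score a fall by the ratio of the target's return count to the isomer's, a rise by the inverse, and a flat or turning row by a neutral one, so I expect this course: falls all the way.

The forecast puts numbers on that row: 14 %, 12.4 %, 8.8 %, 5 % and 2.45 %, so falls all the way. Its ground is that “the target drains back through it much faster than the isomer”.

The simulation gives 14.3 %, 12.6 %, 9.37 %, 5.34 % and 2.59 %, so falls all the way.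

The return count reads true in the flasks. In epsilon, c(target)/c(starting material) reads 0.475 at 2.00 d and 0.439 at 4.00 d, near 0.42. In gamma, with the same count of 11.4, the ratio reads 0.802 at 2.00 d, well above 0.42, and comes down to 0.468 at 4.00 d. The isomer, with a count of 0.981, still stands at 6.11 % of the charge in gamma, against 0.163 % target. The return of target to starting material is the main reason for the low share in gamma: without it the share there is 81.7 % instead of 2.59 %.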